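**Retrosynthetic overview**
1. The ten-membered ring is closed last, at C6–C7, by a Ni-catalysed reductive alkenyl iodide/alkyl iodide coupling of an acyclic diiodide that already carries the epoxide, both esters and all five stereocentres.
2. The C3 carbinol (1,3-anti to C1) and the C1 acetate come from one Evans–Tishchenko reduction (acetaldehyde) of a β-hydroxy ketone; the ketone is unmasked from a 1,1-disubstituted alkene, and the senecioate is added afterwards.
3. The C1–C2 bond and the C1/C2 stereocentres come from a Cr(II) allylation of a cis-epoxy aldehyde (West half) with a 2,3-disubstituted allyl bromide (East half).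
4. West half: (Z)-enynol → dienol → hydroboration/iodination → Sharpless epoxidation → aldehyde. East half: pent-4-yn-1-ol → Zr-catalysed carboalumination/iodination → cross-aldol condensation with 2-methylpropanal → allylic bromide.
5. Ring order: the oxirane first (step 5), the cyclodecene last (step 17).

Assumption: ring atoms are called C1–C10 in the order of the SMILES string (C1 = CH–OAc, C2 = CH–iPr, C3 = CH–O-senecioyl, C5=C6 = E-alkene, C9/C10 = epoxide carbons; the epoxide is cis, C8 and C1 on the same side).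

**Route**

Step 1
Reactants: 1 (2Z)-3-methylpent-2-en-4-yn-1-ol
Product: 2 (2Z)-3-methylpenta-2,4-dien-1-ol
Conditions: H2 (1 atm), Lindlar catalyst, quinoline, EtOAc, 0 °C to rt, stopped after 1 equiv H2
Reagents that add atoms: none
Why: Lindlar semi-hydrogenation stops at the alkene and leaves the Z-trisubstituted alkene unchanged.

Step 2
Reactants: 2 (2Z)-3-methylpenta-2,4-dien-1-ol
Product: 3 tert-butyl(dimethyl){[(2Z)-3-methylpenta-2,4-dien-1-yl]oxy}silane
Conditions: TBSCl, imidazole, DMF, 0 °C to rt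
Reagents that add atoms: tert-butyl(chloro)dimethylsilane, CC(C)(C)[Si](C)(C)Cl
Why: Standard silyl protection keeps the hydroxyl from consuming borane in the next step.

Step 3
Reactants: 3 tert-butyl(dimethyl){[(2Z)-3-methylpenta-2,4-dien-1-yl]oxy}silane
Product: 5 tert-butyl{[(2Z)-5-iodo-3-methylpent-2-en-1-yl]oxy}dimethylsilane, via alkyl-9-BBN adduct 4 (not isolated)
Conditions: 9-BBN, THF, 0 °C to rt; then NaOMe/MeOH, I2, 0 °C
Reagents that add atoms: iodine, II
Why: Brown hydroboration–iodination, in which 9-BBN adds anti-Markovnikov to the terminal vinyl group only (as with isoprene) and base-promoted iodinolysis of the primary C–B bond gives the primary iodide (C7).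

Step 4
Reactants: 5 tert-butyl{[(2Z)-5-iodo-3-methylpent-2-en-1-yl]oxy}dimethylsilane
Product: 6 (2Z)-5-iodo-3-methylpent-2-en-1-ol
Conditions: HF·pyridine, THF, 0 °C
Reagents that add atoms: none
Why: Non-basic fluoride desilylation avoids E2 loss of the homoallylic iodide.

Step 5
Reactants: 6 (2Z)-5-iodo-3-methylpent-2-en-1-ol
Product: 7 [(2R,3S)-3-(2-iodoethyl)-3-methyloxiran-2-yl]methanol
Conditions: Ti(OiPr)4 (10 mol%), D-(−)-diethyl tartrate (14 mol%), t-BuOOH, 4 Å MS, CH2Cl2, −20 °C
Reagents that add atoms: tert-butyl hydroperoxide, CC(C)(C)OO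
Why: Sharpless asymmetric epoxidation, where D-(−)-tartrate gives the (2R,3S) epoxy alcohol (the mirror image of the L-(+)-tartrate/nerol series) and the Z alkene fixes the cis epoxide, so C9 (S) and C10 (R) are set here.

Step 6
Reactants: 7 [(2R,3S)-3-(2-iodoethyl)-3-methyloxiran-2-yl]methanol
Product: 8 (2S,3S)-3-(2-iodoethyl)-3-methyloxirane-2-carbaldehyde
Conditions: TEMPO (10 mol%), PhI(OAc)2, CH2Cl2, rt; used crude
Reagents that add atoms: none
Why: TEMPO/BAIB oxidation is mild enough for an epoxy alcohol and does not touch the epoxide stereocentres or the alkyl iodide.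

Step 7
Reactants: 9 pent-4-yn-1-ol
Product: 11 (4E)-5-iodo-4-methylpent-4-en-1-ol, via alkenylalane 10 (not isolated)
Conditions: AlMe3 (3 equiv), Cp2ZrCl2 (0.25 equiv), CH2Cl2, 0 °C to rt; then I2, THF, −30 °C
Reagents that add atoms: trimethylaluminium, C[Al](C)C; iodine, II
Why: Negishi Zr-catalysed carboalumination adds Me and Al syn across the alkyne and iodinolysis proceeds with retention, which sets the E geometry of the later C5=C6 alkene.

Step 8
Reactants: 11 (4E)-5-iodo-4-methylpent-4-en-1-ol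
Product: 12 (4E)-5-iodo-4-methylpent-4-enal
Conditions: TEMPO (10 mol%), PhI(OAc)2, CH2Cl2, rt
Reagents that add atoms: none
Why: Chemoselective TEMPO/BAIB oxidation of the primary alcohol leaves the alkenyl iodide intact.

Step 9
Reactants: 12 (4E)-5-iodo-4-methylpent-4-enal; 13 2-methylpropanal
Product: 14 (2S,3S)-3-hydroxy-2-[(2E)-3-iodo-2-methylprop-2-en-1-yl]-4-methylpentanal
Conditions: L-proline (10 mol%), DMF, 4 °C; 13 (3 equiv) in the flask, 12 added by syringe pump
Reagents that add atoms: none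
Why: Proline-catalysed enamine cross-aldol (List–MacMillan) uses the unbranched aldehyde as donor and the hindered α-branched aldehyde as acceptor; the two new stereocentres are erased in step 10.

Step 10
Reactants: 14 (2S,3S)-3-hydroxy-2-[(2E)-3-iodo-2-methylprop-2-en-1-yl]-4-methylpentanal
Product: 16 (2E)-2-[(2E)-3-iodo-2-methylprop-2-en-1-yl]-4-methylpent-2-enal, via β-mesylate 15 (not isolated)
Conditions: MsCl, Et3N, CH2Cl2, 0 °C to rt
Reagents that add atoms: none
Why: Mesylation followed by E1cB elimination gives the thermodynamically favoured (E)-2-alkyl enal.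

Step 11
Reactants: 16 (2E)-2-[(2E)-3-iodo-2-methylprop-2-en-1-yl]-4-methylpent-2-enal
Product: 17 (2E)-2-[(2E)-3-iodo-2-methylprop-2-en-1-yl]-4-methylpent-2-en-1-ol
Conditions: NaBH4, CeCl3·7H2O, MeOH, 0 °C
Reagents that add atoms: none
Why: Luche reduction gives clean 1,2-reduction of the enal.

Step 12
Reactants: 17 (2E)-2-[(2E)-3-iodo-2-methylprop-2-en-1-yl]-4-methylpent-2-en-1-ol
Product: 18 (1E,4E)-4-(bromomethyl)-1-iodo-2,6-dimethylhepta-1,4-diene
Conditions: CBr4, PPh3, CH2Cl2, 0 °C
Reagents that add atoms: carbon tetrabromide, BrC(Br)(Br)Br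
Why: Appel bromination is an SN2 displacement at the primary allylic carbon without allylic transposition.

Step 13
Reactants: 8 (2S,3S)-3-(2-iodoethyl)-3-methyloxirane-2-carbaldehyde; 18 (1E,4E)-4-(bromomethyl)-1-iodo-2,6-dimethylhepta-1,4-diene
Product: 20 (1R,2R,5E)-6-iodo-1-[(2R,3S)-3-(2-iodoethyl)-3-methyloxiran-2-yl]-5-methyl-3-methylidene-2-(propan-2-yl)hex-5-en-1-ol, via allylchromium(III) reagent 19 (not isolated)
Conditions: CrCl2 (Ni-free, 4 equiv), THF, 0 °C to rt; 18 (1.3 equiv)
Reagents that add atoms: none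
Why: Nozaki–Hiyama Cr(II) allylation, in which the γ-carbon of the σ-allylchromium adds through a chair transition state with isopropyl equatorial (anti C1–OH/C2–iPr) and Felkin–Anh attack anti to the epoxide C–O bond sets C1 erythro to the epoxide, so C1 (R) and C2 (R) follow from the epoxide of 8, while alkenyl and alkyl iodides are inert to Ni-free CrCl2.

Step 14
Reactants: 20 (1R,2R,5E)-6-iodo-1-[(2R,3S)-3-(2-iodoethyl)-3-methyloxiran-2-yl]-5-methyl-3-methylidene-2-(propan-2-yl)hex-5-en-1-ol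
Product: 22 (1R,2S,5E)-1-hydroxy-6-iodo-1-[(2R,3S)-3-(2-iodoethyl)-3-methyloxiran-2-yl]-5-methyl-2-(propan-2-yl)hex-5-en-3-one, via 1,2-diol 21 (not isolated)
Conditions: OsO4 (2 mol%), NaIO4 (4 equiv), 2,6-lutidine, dioxane/H2O 3:1, rt
Reagents that add atoms: osmium tetroxide (catalytic oxygen carrier), O=[Os](=O)(=O)=O; sodium periodate (terminal oxidant), [Na+].[O-]I(=O)(=O)=O
Why: Lemieux–Johnson cleavage, in which OsO4 dihydroxylates the 1,1-disubstituted alkene in preference to the deactivated trisubstituted iodoalkene and periodate cleaves the diol to the C3 ketone under buffered conditions that do not epimerise C2.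

Step 15
Reactants: 22 (1R,2S,5E)-1-hydroxy-6-iodo-1-[(2R,3S)-3-(2-iodoethyl)-3-methyloxiran-2-yl]-5-methyl-2-(propan-2-yl)hex-5-en-3-one
Product: 24 (1R,2R,3S,5E)-3-hydroxy-6-iodo-1-[(2R,3S)-3-(2-iodoethyl)-3-methyloxiran-2-yl]-5-methyl-2-(propan-2-yl)hex-5-en-1-yl acetate, via acetaldehyde hemiacetal 23 (not isolated)
Conditions: SmI2 (30 mol%), MeCHO (8 equiv), THF, −10 °C
Reagents that add atoms: acetaldehyde, CC=O
Why: Evans–Tishchenko reduction, in which the Sm(III)-bound hemiacetal on O1 delivers hydride intramolecularly to the C3 ketone through a chair transition state, giving the 1,3-anti alcohol (C3 S) and leaving the acetyl group on O1 in the same operation.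

Step 16
Reactants: 24 (1R,2R,3S,5E)-3-hydroxy-6-iodo-1-[(2R,3S)-3-(2-iodoethyl)-3-methyloxiran-2-yl]-5-methyl-2-(propan-2-yl)hex-5-en-1-yl acetate
Product: 25 (1R,2R,3S,5E)-1-(acetyloxy)-6-iodo-1-[(2R,3S)-3-(2-iodoethyl)-3-methyloxiran-2-yl]-5-methyl-2-(propan-2-yl)hex-5-en-3-yl 3-methylbut-2-enoate
Conditions: 3-methylbut-2-enoyl chloride, pyridine, DMAP (cat.), CH2Cl2, 0 °C
Reagents that add atoms: 3-methylbut-2-enoyl chloride, CC(C)=CC(Cl)=O
Why: DMAP-catalysed acylation of the free C3 hydroxyl with a weak base keeps the senecioate conjugated and does not disturb the stereocentres.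

Step 17
Reactants: 25 (1R,2R,3S,5E)-1-(acetyloxy)-6-iodo-1-[(2R,3S)-3-(2-iodoethyl)-3-methyloxiran-2-yl]-5-methyl-2-(propan-2-yl)hex-5-en-3-yl 3-methylbut-2-enoate
Product: 26 target (1S,4E,7S,8R,9R,10R)-9-(acetyloxy)-1,5-dimethyl-8-(propan-2-yl)-11-oxabicyclo[8.1.0]undec-4-en-7-yl 3-methylbut-2-enoate
Conditions: NiI2·xH2O (15 mol%), 4,4′-di-tert-butyl-2,2′-bipyridine (15 mol%), Zn dust (3 equiv), pyridine (cat.), DMA, 40 °C, syringe-pump addition of 25 (final 1–2 mM)
Reagents that add atoms: none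
Why: Proposed new method: a Ni-catalysed intramolecular reductive cross-electrophile coupling closes the ten-membered ring between an alkenyl iodide and an unactivated primary alkyl iodide – Ni(0)/dtbbpy inserts into the C6–I bond with retention of the E geometry, Ni(I) turns the primary iodide into a C7 radical, and at high dilution this tethered radical is captured by the alkenyl-Ni(II) centre of the same molecule to give a Ni(III) species that reductively eliminates the C6–C7 bond while Zn returns Ni(0); the closest known reaction type is the intermolecular Ni-catalysed alkenyl halide/alkyl halide reductive coupling and its small-ring intramolecular use, not yet shown for a medium carbocycle, and the esters and the trisubstituted epoxide should not be reduced under these conditions.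

**Compound list**
1 | (2Z)-3-methylpent-2-en-4-yn-1-ol | OC/C=C(C)\C#C | starting material
2 | (2Z)-3-methylpenta-2,4-dien-1-ol | OC/C=C(C)\C=C | intermediate
3 | tert-butyl(dimethyl){[(2Z)-3-methylpenta-2,4-dien-1-yl]oxy}silane | CC(C)(C)[Si](C)(C)OC/C=C(C)\C=C | intermediate
4 | 9-[(3Z)-5-{[tert-butyl(dimethyl)silyl]oxy}-3-methylpent-3-en-1-yl]-9-borabicyclo[3.3.1]nonane | CC(C)(C)[Si](C)(C)OC/C=C(C)\CCB1C2CCCC1CCC2 | intermediate
5 | tert-butyl{[(2Z)-5-iodo-3-methylpent-2-en-1-yl]oxy}dimethylsilane | CC(C)(C)[Si](C)(C)OC/C=C(C)\CCI | intermediate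
6 | (2Z)-5-iodo-3-methylpent-2-en-1-ol | OC/C=C(C)\CCI | intermediate
7 | [(2R,3S)-3-(2-iodoethyl)-3-methyloxiran-2-yl]methanol | ICC[C@]1(C)O[C@@H]1CO | intermediate
8 | (2S,3S)-3-(2-iodoethyl)-3-methyloxirane-2-carbaldehyde | ICC[C@]1(C)O[C@@H]1C=O | intermediate
9 | pent-4-yn-1-ol | OCCCC#C | starting material
10 | [(1E)-5-[(dimethylalumanyl)oxy]-2-methylpent-1-en-1-yl](dimethyl)alumane | C[Al](C)OCCC/C(C)=C/[Al](C)C | intermediate
11 | (4E)-5-iodo-4-methylpent-4-en-1-ol | OCCC/C(C)=C/I | intermediate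
12 | (4E)-5-iodo-4-methylpent-4-enal | O=CCC/C(C)=C/I | intermediate
13 | 2-methylpropanal | CC(C)C=O | starting material
14 | (2S,3S)-3-hydroxy-2-[(2E)-3-iodo-2-methylprop-2-en-1-yl]-4-methylpentanal (anti) | O=C[C@@H](C/C(C)=C/I)[C@@H](O)C(C)C | intermediate
15 | (2S,3S)-2-[(2E)-3-iodo-2-methylprop-2-en-1-yl]-4-methyl-1-oxopentan-3-yl methanesulfonate | O=C[C@@H](C/C(C)=C/I)[C@@H](OS(C)(=O)=O)C(C)C | intermediate
16 | (2E)-2-[(2E)-3-iodo-2-methylprop-2-en-1-yl]-4-methylpent-2-enal | O=C/C(C/C(C)=C/I)=C/C(C)C | intermediate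
17 | (2E)-2-[(2E)-3-iodo-2-methylprop-2-en-1-yl]-4-methylpent-2-en-1-ol | OC/C(C/C(C)=C/I)=C/C(C)C | intermediate
18 | (1E,4E)-4-(bromomethyl)-1-iodo-2,6-dimethylhepta-1,4-diene | BrC/C(C/C(C)=C/I)=C/C(C)C | intermediate
19 | dichloro{(2E)-2-[(2E)-3-iodo-2-methylprop-2-en-1-yl]-4-methylpent-2-en-1-yl}chromium(III), THF-solvated | Cl[Cr](Cl)C/C(C/C(C)=C/I)=C/C(C)C | intermediate
20 | (1R,2R,5E)-6-iodo-1-[(2R,3S)-3-(2-iodoethyl)-3-methyloxiran-2-yl]-5-methyl-3-methylidene-2-(propan-2-yl)hex-5-en-1-ol | ICC[C@]1(C)O[C@@H]1[C@H](O)[C@H](C(C)C)C(=C)C/C(C)=C/I | intermediate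
21 | (5E)-3-(hydroxymethyl)-6-iodo-1-[3-(2-iodoethyl)-3-methyloxiran-2-yl]-5-methyl-2-(propan-2-yl)hex-5-ene-1,3-diol, stereocentres of 20 retained, both C3 epimers | ICC[C@]1(C)O[C@@H]1[C@H](O)[C@H](C(C)C)C(O)(CO)C/C(C)=C/I | intermediate
22 | (1R,2S,5E)-1-hydroxy-6-iodo-1-[(2R,3S)-3-(2-iodoethyl)-3-methyloxiran-2-yl]-5-methyl-2-(propan-2-yl)hex-5-en-3-one | ICC[C@]1(C)O[C@@H]1[C@H](O)[C@H](C(C)C)C(=O)C/C(C)=C/I | intermediate
23 | 1-hydroxyethyl ether (hemiacetal, Sm-bound) on O1 of 22, stereocentres of 22 retained, hemiacetal carbon undefined | ICC[C@]1(C)O[C@@H]1[C@H](OC(C)O)[C@H](C(C)C)C(=O)C/C(C)=C/I | intermediate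
24 | (1R,2R,3S,5E)-3-hydroxy-6-iodo-1-[(2R,3S)-3-(2-iodoethyl)-3-methyloxiran-2-yl]-5-methyl-2-(propan-2-yl)hex-5-en-1-yl acetate | ICC[C@]1(C)O[C@@H]1[C@H](OC(C)=O)[C@H](C(C)C)[C@@H](O)C/C(C)=C/I | intermediate
25 | (1R,2R,3S,5E)-1-(acetyloxy)-6-iodo-1-[(2R,3S)-3-(2-iodoethyl)-3-methyloxiran-2-yl]-5-methyl-2-(propan-2-yl)hex-5-en-3-yl 3-methylbut-2-enoate | ICC[C@]1(C)O[C@@H]1[C@H](OC(C)=O)[C@H](C(C)C)[C@@H](OC(=O)C=C(C)C)C/C(C)=C/I | intermediate
26 | (1S,4E,7S,8R,9R,10R)-9-(acetyloxy)-1,5-dimethyl-8-(propan-2-yl)-11-oxabicyclo[8.1.0]undec-4-en-7-yl 3-methylbut-2-enoate | CC(=O)O[C@@H]1[C@H](C(C)C)[C@@H](OC(=O)C=C(C)C)C/C(C)=C/CC[C@]2(C)O[C@H]12 | target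

**Step count and weak points**

Total: 17 steps. Longest linear sequence: 11 steps (steps 1–6 then 13–17; the East branch, steps 7–12 then 13–17, is equally long).

The three steps most likely to fail:

Step 13 (hindered Cr allylation; anti and Felkin selectivity both rest on substrate control). The fallback replaces the equilibrating allylchromium reagent with a geometrically defined allylboronate. It sets out from alcohol 17: pincer-Pd(II)-catalysed borylation of the allylic alcohol with bis(pinacolato)diboron (Szabó conditions, no Pd(0), so the alkenyl iodide survives) gives 2-[2-(3-iodo-2-methylprop-2-en-1-yl)-4-methylpent-2-en-1-yl]-4,4,5,5-tetramethyl-1,3,2-dioxaborolane F1, with the boron-bearing CH2 trans to isopropyl. Thermal allylboration of aldehyde 8 (toluene, 4 Å MS, 40 °C) through the closed chair transition state turns that geometry into the anti relationship. After aqueous work-up it comes back to the route at 20.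

Step 15 (Evans–Tishchenko on a β-hydroxy ketone that carries an epoxide next to the carbinol and a β,γ-unsaturated ketone). The fallback separates reduction and acylation. It sets out from 22: Evans–Saksena reduction with Me4NBH(OAc)3 in MeCN/AcOH at −30 °C gives the anti diol (1R,2R,3S,5E)-6-iodo-1-[(2R,3S)-3-(2-iodoethyl)-3-methyloxiran-2-yl]-5-methyl-2-(propan-2-yl)hex-5-ene-1,3-diol F2. One equivalent of 3-methylbut-2-enoyl chloride in pyridine at −30 °C should acylate the less hindered C3 hydroxyl (C1–OH is flanked by the epoxide and the branched C2) to give the hydroxy ester (1R,2S,3S,5E)-1-hydroxy-6-iodo-1-[(2R,3S)-3-(2-iodoethyl)-3-methyloxiran-2-yl]-5-methyl-2-(propan-2-yl)hex-5-en-3-yl 3-methylbut-2-enoate F3. Acetylation (Ac2O, DMAP, pyridine) comes back to the route at 25.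

Step 17 (the proposed new macrocyclisation; risks are oligomerisation, protodehalogenation and slow ring closure of a strained medium ring). The fallback uses known two-electron chemistry with a preformed nucleophile. It sets out from 25: zinc insertion (Zn dust, LiCl, THF, 25 °C) takes place only at the C(sp3)–I bond and gives the alkylzinc iodide of 25 (C7–ZnI, alkenyl iodide and all stereocentres unchanged) F4. Slow addition of F4 to Pd2(dba)3/SPhos in THF at 50 °C (intramolecular Negishi coupling) closes the C6–C7 bond and comes back to the route at 26.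

**Further compounds**
F1 | step 13 | 2-[2-(3-iodo-2-methylprop-2-en-1-yl)-4-methylpent-2-en-1-yl]-4,4,5,5-tetramethyl-1,3,2-dioxaborolane (E iodoalkene; CH2B trans to isopropyl) | CC1(C)OB(OC1(C)C)C/C(C/C(C)=C/I)=C/C(C)C
F2 | step 15 | (1R,2R,3S,5E)-6-iodo-1-[(2R,3S)-3-(2-iodoethyl)-3-methyloxiran-2-yl]-5-methyl-2-(propan-2-yl)hex-5-ene-1,3-diol | ICC[C@]1(C)O[C@@H]1[C@H](O)[C@H](C(C)C)[C@@H](O)C/C(C)=C/I
F3 | step 15 | (1R,2S,3S,5E)-1-hydroxy-6-iodo-1-[(2R,3S)-3-(2-iodoethyl)-3-methyloxiran-2-yl]-5-methyl-2-(propan-2-yl)hex-5-en-3-yl 3-methylbut-2-enoate | ICC[C@]1(C)O[C@@H]1[C@H](O)[C@H](C(C)C)[C@@H](OC(=O)C=C(C)C)C/C(C)=C/I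
F4 | step 17 | alkylzinc iodide of 25 (C7–ZnI; alkenyl iodide, esters, epoxide and stereocentres as in 25) | I[Zn]CC[C@]1(C)O[C@@H]1[C@H](OC(C)=O)[C@H](C(C)C)[C@@H](OC(=O)C=C(C)C)C/C(C)=C/I
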